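**Strategy.** The bicyclo[3.3.1]non-2-ene is cut at its only ring alkene, C2=C3 (C1 and C5 are the bridgeheads, C9 the acetoxy bridge). Ring-closing metathesis joins a 1,1-disubstituted vinyl arm on C1 to an allyl arm on C5 of a 2,2,6,6-tetrasubstituted cyclohexanone and closes the cyclohexene ring C1–C2–C3–C4–C5–C9 in one operation. The step exploits the fact that both quaternary bridgeheads flank the C9 carbonyl of the cyclohexane ring C1–C9–C5–C6–C7–C8: in the chair with the C8 side chain equatorial both arms stand 1,3-diaxial, so only the correct diastereomer can cyclise. The precursor is built from (R)-citronellal by an organocatalytic annulation and three enolate functionalisations.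

Key step: step 8

Remark: atom labels follow bicyclo[3.3.1]nonane numbering of the target (C1 formyl bridgehead, C2 formyl alkene carbon, C5 methyl bridgehead, C8 side-chain carbon, C9 acetoxy carbon; ring A = C1, C2, C3, C4, C5, C9; ring B = C1, C9, C5, C6, C7, C8); compounds 1, 4 and 9 are taken as commercial.

Step 1
Reactants: 1 (R)-citronellal, (3R)-3,7-dimethyloct-6-enal
Product: 2 (4R)-1-methoxy-4,8-dimethylnona-1,7-diene (E/Z mixture)
Conditions: MeOCH2PPh3Cl, KOtBu, THF, 0 °C → rt
Reagents that add atoms: (methoxymethyl)triphenylphosphonium chloride, COC[P+](c1ccccc1)(c1ccccc1)c1ccccc1.[Cl-]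
Why: Wittig olefination with the methoxymethylene ylide homologates the aldehyde by one carbon to the enol ether; the chiral-pool stereocentre is β to the carbonyl and is not touched.

Step 2
Reactants: 2 (4R)-1-methoxy-4,8-dimethylnona-1,7-diene
Product: 3 (2E,4R)-4,8-dimethylnona-2,7-dienal
Conditions: Pd(OAc)2 (10 mol%), Cu(OAc)2 (20 mol%), O2 (1 atm), NaHCO3, MeCN/H2O, rt
Reagents that add atoms: water, O
Why: Saegusa–Ito-type dehydrogenation (oxypalladation of the electron-rich enol ether by divalent palladium, β-hydride elimination, hydrolysis of the oxocarbenium ion) should give the (E)-enal, while the isolated trisubstituted alkene is far less reactive and the γ-stereocentre is not involved.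

Step 3
Reactants: 3 (2E,4R)-4,8-dimethylnona-2,7-dienal; 4 tert-butyl 3-oxopentanoate
Product: 6 (5R)-2-methyl-5-[(2R)-6-methylhept-5-en-2-yl]cyclohex-2-en-1-one, via Michael adduct 5 (not isolated)
Conditions: (S)-2-[diphenyl(trimethylsilyloxy)methyl]pyrrolidine (10 mol%), PhCO2H (10 mol%), toluene, rt; then TsOH·H2O (20 mol%), 80 °C
Reagents that add atoms: none
Why: iminium-catalysed Michael addition of the β-ketoester, then acid-promoted intramolecular aldol condensation and loss of the tert-butyl ester as isobutene and CO2 (organocatalytic cyclohexenone annulation); the new ring stereocentre (C8) is set under catalyst control by attack anti to the diphenyl(silyloxy)methyl group of the (E)-iminium ion.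

Step 4
Reactants: 6 (5R)-2-methyl-5-[(2R)-6-methylhept-5-en-2-yl]cyclohex-2-en-1-one
Product: 8 (2R,5R)-2-methyl-5-[(2R)-6-methylhept-5-en-2-yl]-2-(prop-2-en-1-yl)cyclohexan-1-one, via lithium enolate 7 (not isolated)
Conditions: LiBH(s-Bu)3 (L-Selectride), THF, −78 °C; then allyl bromide, DMPU, −78 °C → rt
Reagents that add atoms: allyl bromide, C=CCBr
Why: conjugate reduction gives the regiodefined tetrasubstituted enolate, and axial allylation through a chair-like transition state with the side chain equatorial should place the allyl group cis to the side chain at the new quaternary centre C5 (the sense known for dihydrocarvone-type enolates).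

Step 5
Reactants: 8 (2R,5R)-2-methyl-5-[(2R)-6-methylhept-5-en-2-yl]-2-(prop-2-en-1-yl)cyclohexan-1-one; 9 methyl 2,2-dimethoxyacetate
Product: 10 (2R,5S)-6-(2,2-dimethoxyacetyl)-2-methyl-5-[(2R)-6-methylhept-5-en-2-yl]-2-(prop-2-en-1-yl)cyclohexan-1-one (C6 epimers and enol tautomers)
Conditions: NaH (2.5 equiv), THF, 0 → 60 °C; aq. NH4Cl
Reagents that add atoms: none
Why: crossed Claisen condensation at the only enolisable position (C1) with the activated ester, driven by deprotonation of the 1,3-diketone formed; the new methine is configurationally labile, so no stereochemistry is fixed here.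

Step 6
Reactants: 10 (2R,5S)-6-(2,2-dimethoxyacetyl)-2-methyl-5-[(2R)-6-methylhept-5-en-2-yl]-2-(prop-2-en-1-yl)cyclohexan-1-one
Product: 11 (2R,5S,6S)-6-(2,2-dimethoxyacetyl)-6-(dimethoxymethyl)-2-methyl-5-[(2R)-6-methylhept-5-en-2-yl]-2-(prop-2-en-1-yl)cyclohexan-1-one
Conditions: HC(OMe)3, BF3·OEt2, CH2Cl2, −30 °C; then 10, i-Pr2NEt, −78 → −20 °C
Reagents that add atoms: trimethyl orthoformate, COC(OC)OC
Why: C-alkylation of the diketone enol by the dimethoxycarbenium ion (orthoformate/BF3 α-dialkoxymethylation of enolisable carbonyl compounds) should occur anti to the neighbouring side chain, which A(1,3) strain holds pseudo-axial, so that the acyl arm ends cis to the side chain and to the allyl group at the quaternary centre C1.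

Step 7
Reactants: 11 (2R,5S,6S)-6-(2,2-dimethoxyacetyl)-6-(dimethoxymethyl)-2-methyl-5-[(2R)-6-methylhept-5-en-2-yl]-2-(prop-2-en-1-yl)cyclohexan-1-one
Product: 12 (2R,5S,6S)-6-(dimethoxymethyl)-6-(3,3-dimethoxyprop-1-en-2-yl)-2-methyl-5-[(2R)-6-methylhept-5-en-2-yl]-2-(prop-2-en-1-yl)cyclohexan-1-one
Conditions: Cp2Ti(μ-CH2)(μ-Cl)AlMe2 (Tebbe reagent, 1.1 equiv), pyridine, THF/toluene, −40 → 0 °C
Reagents that add atoms: Tebbe reagent, C[Al-]1(C)C[Ti](C2C=CC=C2)(C2C=CC=C2)[Cl+]1
Why: Tebbe methylenation ([2+2] addition of Cp2Ti=CH2 to C=O and cycloreversion) should take the exocyclic α-ketoacetal ketone in preference to the ring ketone flanked by two quaternary carbons, and the non-basic reagent avoids retro-Claisen cleavage of the non-enolisable 1,3-diketone.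

Step 8
Reactants: 12 (2R,5S,6S)-6-(dimethoxymethyl)-6-(3,3-dimethoxyprop-1-en-2-yl)-2-methyl-5-[(2R)-6-methylhept-5-en-2-yl]-2-(prop-2-en-1-yl)cyclohexan-1-one
Product: 13 (1S,5R,8S)-1,2-bis(dimethoxymethyl)-5-methyl-8-[(2R)-6-methylhept-5-en-2-yl]bicyclo[3.3.1]non-2-en-9-one
Conditions: second-generation Hoveyda–Grubbs catalyst RuCl2(H2IMes)(=CH-2-i-PrOC6H4) (10 mol%), toluene (0.005 M), 80 °C, argon sparge
Reagents that add atoms: none
Why: The ruthenium alkylidene initiates at the monosubstituted allyl terminus on C5, adds intramolecularly to the 1,1-disubstituted alkene on C1 through a ruthenacyclobutane that carries the two substituents of C2 on the carbon remote from ruthenium, and cycloreversion releases ethene and the C2=C3 bond. The closest known reaction type is ring-closing metathesis of cis-2,6-dialkenylcyclohexanones to bicyclo[3.3.1]non-2-en-9-ones, including closures to trisubstituted alkenes next to quaternary carbons. The six-membered ring A is closed by alkene–alkene metathesis between two arms that stand 1,3-diaxial on ring B across the C9 carbonyl. No stereocentre is created: the cis relationship of the bridgeheads C1 and C5 is already fixed, and the step proof-reads it, since an epimer at C1 or C5 has one arm equatorial and cannot cyclise. The step needs site selectivity among four alkenes and cyclisation over oligomerisation: the trisubstituted side-chain alkene is inert to the catalyst and would only give rings of ten or more members, and high dilution with removal of ethene favours closure.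

Step 9
Reactants: 13 (1S,5R,8S)-1,2-bis(dimethoxymethyl)-5-methyl-8-[(2R)-6-methylhept-5-en-2-yl]bicyclo[3.3.1]non-2-en-9-one
Product: 14 (1R,5R,8S,9R)-1,2-bis(dimethoxymethyl)-5-methyl-8-[(2R)-6-methylhept-5-en-2-yl]bicyclo[3.3.1]non-2-en-9-ol
Conditions: LiAlH4, THF, −20 → 0 °C
Reagents that add atoms: none
Why: hydride addition to the bridging ketone should come from the face over ring A, which has only one pseudo-axial hydrogen (at C4) against two axial hydrogens (C6, C8) over ring B, giving the C9 alcohol syn to the saturated bridge.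

Step 10
Reactants: 14 (1R,5R,8S,9R)-1,2-bis(dimethoxymethyl)-5-methyl-8-[(2R)-6-methylhept-5-en-2-yl]bicyclo[3.3.1]non-2-en-9-ol
Product: 15 (1R,5R,8S,9R)-1,2-bis(dimethoxymethyl)-5-methyl-8-[(2R)-6-methylhept-5-en-2-yl]bicyclo[3.3.1]non-2-en-9-yl acetate
Conditions: Ac2O, DMAP, Et3N, CH2Cl2, 40 °C
Reagents that add atoms: acetic anhydride, CC(=O)OC(C)=O
Why: DMAP-catalysed acylation of the hindered secondary alcohol under basic conditions, to which both acetals are stable; the stereocentre is not affected.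

Step 11
Reactants: 15 (1R,5R,8S,9R)-1,2-bis(dimethoxymethyl)-5-methyl-8-[(2R)-6-methylhept-5-en-2-yl]bicyclo[3.3.1]non-2-en-9-yl acetate
Product: 16 (1R,5R,8S,9R)-1,2-diformyl-5-methyl-8-[(2R)-6-methylhept-5-en-2-yl]bicyclo[3.3.1]non-2-en-9-yl acetate (target)
Conditions: 1 M aq. HCl, THF, rt
Reagents that add atoms: water, O
Why: acid-catalysed hydrolysis of both dimethyl acetals releases the enal and the bridgehead aldehyde; C1 is quaternary, so neither epimerisation nor β-elimination of acetate is possible, and the acetate and both alkenes should survive dilute acid.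

Compound list
1 | (R)-citronellal, (3R)-3,7-dimethyloct-6-enal | O=CC[C@H](C)CCC=C(C)C | starting material
2 | (4R)-1-methoxy-4,8-dimethylnona-1,7-diene (E/Z mixture) | COC=CC[C@H](C)CCC=C(C)C | intermediate
3 | (2E,4R)-4,8-dimethylnona-2,7-dienal | O=C/C=C/[C@H](C)CCC=C(C)C | intermediate
4 | tert-butyl 3-oxopentanoate | CCC(=O)CC(=O)OC(C)(C)C | starting material
5 | tert-butyl (3S)-3-[(2R)-6-methylhept-5-en-2-yl]-5-oxo-2-propanoylpentanoate (both C2 epimers) | CCC(=O)C(C(=O)OC(C)(C)C)[C@H]([C@H](C)CCC=C(C)C)CC=O | intermediate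
6 | (5R)-2-methyl-5-[(2R)-6-methylhept-5-en-2-yl]cyclohex-2-en-1-one | O=C1C[C@H]([C@H](C)CCC=C(C)C)CC=C1C | intermediate
7 | lithium (5R)-2-methyl-5-[(2R)-6-methylhept-5-en-2-yl]cyclohex-1-en-1-olate | [Li+].[O-]C1=C(C)CC[C@@H]([C@H](C)CCC=C(C)C)C1 | intermediate
8 | (2R,5R)-2-methyl-5-[(2R)-6-methylhept-5-en-2-yl]-2-(prop-2-en-1-yl)cyclohexan-1-one | C=CC[C@@]1(C)CC[C@@H]([C@H](C)CCC=C(C)C)CC1=O | intermediate
9 | methyl 2,2-dimethoxyacetate | COC(OC)C(=O)OC | starting material
10 | (2R,5S)-6-(2,2-dimethoxyacetyl)-2-methyl-5-[(2R)-6-methylhept-5-en-2-yl]-2-(prop-2-en-1-yl)cyclohexan-1-one (C6 epimers, enol tautomers) | C=CC[C@@]1(C)CC[C@@H]([C@H](C)CCC=C(C)C)C(C(=O)C(OC)OC)C1=O | intermediate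
11 | (2R,5S,6S)-6-(2,2-dimethoxyacetyl)-6-(dimethoxymethyl)-2-methyl-5-[(2R)-6-methylhept-5-en-2-yl]-2-(prop-2-en-1-yl)cyclohexan-1-one | C=CC[C@@]1(C)CC[C@@H]([C@H](C)CCC=C(C)C)[C@@](C(OC)OC)(C(=O)C(OC)OC)C1=O | intermediate
12 | (2R,5S,6S)-6-(dimethoxymethyl)-6-(3,3-dimethoxyprop-1-en-2-yl)-2-methyl-5-[(2R)-6-methylhept-5-en-2-yl]-2-(prop-2-en-1-yl)cyclohexan-1-one | C=CC[C@@]1(C)CC[C@@H]([C@H](C)CCC=C(C)C)[C@@](C(OC)OC)(C(=C)C(OC)OC)C1=O | intermediate
13 | (1S,5R,8S)-1,2-bis(dimethoxymethyl)-5-methyl-8-[(2R)-6-methylhept-5-en-2-yl]bicyclo[3.3.1]non-2-en-9-one | O=C1[C@@]2(C)CC=C(C(OC)OC)[C@]1(C(OC)OC)[C@H]([C@H](C)CCC=C(C)C)CC2 | intermediate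
14 | (1R,5R,8S,9R)-1,2-bis(dimethoxymethyl)-5-methyl-8-[(2R)-6-methylhept-5-en-2-yl]bicyclo[3.3.1]non-2-en-9-ol | O[C@@H]1[C@@]2(C)CC=C(C(OC)OC)[C@]1(C(OC)OC)[C@H]([C@H](C)CCC=C(C)C)CC2 | intermediate
15 | (1R,5R,8S,9R)-1,2-bis(dimethoxymethyl)-5-methyl-8-[(2R)-6-methylhept-5-en-2-yl]bicyclo[3.3.1]non-2-en-9-yl acetate | CC(=O)O[C@@H]1[C@@]2(C)CC=C(C(OC)OC)[C@]1(C(OC)OC)[C@H]([C@H](C)CCC=C(C)C)CC2 | intermediate
16 | (1R,5R,8S,9R)-1,2-diformyl-5-methyl-8-[(2R)-6-methylhept-5-en-2-yl]bicyclo[3.3.1]non-2-en-9-yl acetate | CC(=O)O[C@@H]1[C@@]2(C)CC=C(C=O)[C@]1(C=O)[C@H]([C@H](C)CCC=C(C)C)CC2 | target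

Total step count: 11. Longest linear sequence: 11 steps (1 to 16).

Steps most likely to fail

Step 8. The catalyst may fail to turn over at the congested 1,1-disubstituted alkene, so that catalyst decomposition and intermolecular metathesis of the allyl group take over. The fallback replaces metathesis by an intramolecular Wittig olefination of the C2 ketone and sets out from enone 6. Reductive alkylation (LiBH(s-Bu)3, then 2-(tert-butyldimethylsilyloxy)ethyl trifluoromethanesulfonate) would give the silyloxyethyl ketone F1. Claisen condensation with 9 as in step 5 would give the diketone F2, and dimethoxymethylation as in step 6 the quaternary diketone F3. Bu4NF would free the primary alcohol F4; I2, PPh3 and imidazole would give the iodide F5; PPh3 in MeCN at 80 °C would give the phosphonium iodide F6. KN(SiMe3)2 in THF would then generate the ylide at C3, which should olefinate the C2 ketone through a six-membered transition state and rejoin the route at 13.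

Step 7. Methylenation of the hindered exocyclic ketone may stall, may also attack the ring ketone, or may be overtaken by retro-Claisen cleavage of the diketone. The fallback bypasses the methylenation and sets out from 11. One equivalent of the Schrock alkylidene Mo(=CHCMe2Ph)(=N-2,6-i-Pr2C6H3)[OCMe(CF3)2]2 in benzene at rt would exchange with the allyl group, and the molybdenum alkylidene formed at C3 would olefinate the C2 ketone intramolecularly (tandem olefin metathesis and carbonyl olefination). Only the C2 ketone can give a six-membered ring, so the site selectivity is built in. The sequence rejoins the route at 13 and makes no new isolated compound.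

Step 6. The carbenium ion may alkylate the enol oxygen or be captured by the trisubstituted side-chain alkene, and facial selectivity at the crowded methine may be poor. The fallback builds the 1,1-disubstituted alkene by aldehyde α-methylenation on a monoketone and sets out from 8. LiN(i-Pr)2, then 2-(tert-butyldimethylsilyloxy)ethyl trifluoromethanesulfonate, would give the silyloxyethyl ketone F7. The same orthoformate/BF3·OEt2/i-Pr2NEt protocol, here at the more substituted α-carbon of a simple ketone and anti to the side chain, would give the β-keto acetal F8. Bu4NF would give the alcohol F9 and Dess–Martin periodinane the aldehyde F10. Aqueous CH2O with pyrrolidinium propionate in i-PrOH at 45 °C would give the 2-substituted acrolein F11. HC(OMe)3 and PPTS in MeOH would then give the acetal and rejoin the route at 12.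

Further compounds
F1 | step 8 | (2R,5R)-2-[2-(tert-butyldimethylsilyloxy)ethyl]-2-methyl-5-[(2R)-6-methylhept-5-en-2-yl]cyclohexan-1-one | CC(C)(C)[Si](C)(C)OCC[C@@]1(C)CC[C@@H]([C@H](C)CCC=C(C)C)CC1=O
F2 | step 8 | (2R,5S)-2-[2-(tert-butyldimethylsilyloxy)ethyl]-6-(2,2-dimethoxyacetyl)-2-methyl-5-[(2R)-6-methylhept-5-en-2-yl]cyclohexan-1-one (C6 epimers) | CC(C)(C)[Si](C)(C)OCC[C@@]1(C)CC[C@@H]([C@H](C)CCC=C(C)C)C(C(=O)C(OC)OC)C1=O
F3 | step 8 | (2R,5S,6S)-2-[2-(tert-butyldimethylsilyloxy)ethyl]-6-(2,2-dimethoxyacetyl)-6-(dimethoxymethyl)-2-methyl-5-[(2R)-6-methylhept-5-en-2-yl]cyclohexan-1-one | CC(C)(C)[Si](C)(C)OCC[C@@]1(C)CC[C@@H]([C@H](C)CCC=C(C)C)[C@@](C(OC)OC)(C(=O)C(OC)OC)C1=O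
F4 | step 8 | (2R,5S,6S)-6-(2,2-dimethoxyacetyl)-6-(dimethoxymethyl)-2-(2-hydroxyethyl)-2-methyl-5-[(2R)-6-methylhept-5-en-2-yl]cyclohexan-1-one | OCC[C@@]1(C)CC[C@@H]([C@H](C)CCC=C(C)C)[C@@](C(OC)OC)(C(=O)C(OC)OC)C1=O
F5 | step 8 | (2R,5S,6S)-6-(2,2-dimethoxyacetyl)-6-(dimethoxymethyl)-2-(2-iodoethyl)-2-methyl-5-[(2R)-6-methylhept-5-en-2-yl]cyclohexan-1-one | ICC[C@@]1(C)CC[C@@H]([C@H](C)CCC=C(C)C)[C@@](C(OC)OC)(C(=O)C(OC)OC)C1=O
F6 | step 8 | triphenylphosphonium iodide of F5 (PPh3 in place of iodine on the ethyl arm) | [I-].c1ccccc1[P+](c1ccccc1)(c1ccccc1)CC[C@@]1(C)CC[C@@H]([C@H](C)CCC=C(C)C)[C@@](C(OC)OC)(C(=O)C(OC)OC)C1=O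
F0 | step 7 | none | none
F7 | step 6 | (2R,5S)-6-[2-(tert-butyldimethylsilyloxy)ethyl]-2-methyl-5-[(2R)-6-methylhept-5-en-2-yl]-2-(prop-2-en-1-yl)cyclohexan-1-one (C6 epimers) | C=CC[C@@]1(C)CC[C@@H]([C@H](C)CCC=C(C)C)C(CCO[Si](C)(C)C(C)(C)C)C1=O
F8 | step 6 | (2R,5S,6R)-6-[2-(tert-butyldimethylsilyloxy)ethyl]-6-(dimethoxymethyl)-2-methyl-5-[(2R)-6-methylhept-5-en-2-yl]-2-(prop-2-en-1-yl)cyclohexan-1-one | C=CC[C@@]1(C)CC[C@@H]([C@H](C)CCC=C(C)C)[C@@](C(OC)OC)(CCO[Si](C)(C)C(C)(C)C)C1=O
F9 | step 6 | (2R,5S,6R)-6-(dimethoxymethyl)-6-(2-hydroxyethyl)-2-methyl-5-[(2R)-6-methylhept-5-en-2-yl]-2-(prop-2-en-1-yl)cyclohexan-1-one | C=CC[C@@]1(C)CC[C@@H]([C@H](C)CCC=C(C)C)[C@@](C(OC)OC)(CCO)C1=O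
F10 | step 6 | (2R,5S,6R)-6-(dimethoxymethyl)-2-methyl-5-[(2R)-6-methylhept-5-en-2-yl]-6-(2-oxoethyl)-2-(prop-2-en-1-yl)cyclohexan-1-one | C=CC[C@@]1(C)CC[C@@H]([C@H](C)CCC=C(C)C)[C@@](C(OC)OC)(CC=O)C1=O
F11 | step 6 | (2R,5S,6S)-6-(dimethoxymethyl)-2-methyl-5-[(2R)-6-methylhept-5-en-2-yl]-6-(3-oxoprop-1-en-2-yl)-2-(prop-2-en-1-yl)cyclohexan-1-one | C=CC[C@@]1(C)CC[C@@H]([C@H](C)CCC=C(C)C)[C@@](C(OC)OC)(C(=C)C=O)C1=O
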